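**Plan**

- Retrosynthesis: ring A of the flavanone half is first taken back to its 7-silyloxy-5-oxo-5,6,7,8-tetrahydro form. Ring C is then cut at C2–C3 and O1–C8a (aldehyde 17 plus diene 16), followed by C4–C4a (C-acylation of dione 12 by arylacetic acid 8), the aryl–CH2 bond (Negishi coupling) and the pyranone ring of the flavone half (chalcone 5).
- Enabling feature: ring C is a 2,3-dihydropyran-4-one whose C4a=C8a double bond is shared with ring A, and the 5,7-dihydroxy ring A is the aromatic tautomer of a 5,7-dioxo ring that one oxidation of a C7 carbinol supplies. In the reduced series C8a(OMe)=C4a–C4(OSiMe3)=C3 is therefore a 1-methoxy-3-silyloxy diene.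
- Forward order: flavone ring (steps 1–6), reduced ring A from phloroglucinol (steps 7–8), union and diene (steps 9–11), ring C (step 12), aromatisation of ring A (steps 13–14), debenzylation (step 15).
- Stereochemistry: C2 (S) from Si-face addition to 17 under an (S)-BINOL–titanium Lewis acid; C3 (R) by equilibration to the trans-2,3-diaryl arrangement; the racemic C7 centre is erased on aromatisation.

Key step: step 12

Abbreviation: ArF = 2-(benzyloxy)-5-[5-(benzyloxy)-7-methoxy-4-oxo-4H-chromen-2-yl]phenyl; atom numbers O1 to C8a are those of the flavanone half of the target.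

Assumption: dione 12 is achiral and nothing differentiates its two carbonyl groups, so 15, 16, 18, 19 and 20 arise as both configurations at the ring-A carbinol carbon (C7); the SMILES show the R form, both are carried together, and the centre disappears in step 14.

**Route**

Step 1
Reactants: 1 3-bromo-4-hydroxybenzaldehyde
Product: 2 4-(benzyloxy)-3-bromobenzaldehyde
Conditions: BnBr, K2CO3, DMF, rt
Reagents that add atoms: benzyl bromide, BrCc1ccccc1
Why: Williamson etherification of the phenoxide with a primary benzylic halide should be clean, the aldehyde and the aryl bromide being inert to carbonate.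

Step 2
Reactants: 3 2',6'-dihydroxy-4'-methoxyacetophenone
Product: 4 2'-(benzyloxy)-6'-hydroxy-4'-methoxyacetophenone
Conditions: BnBr (1.05 equiv), K2CO3, acetone, reflux
Reagents that add atoms: benzyl bromide, BrCc1ccccc1
Why: Williamson mono-etherification should stop after one alkylation because the remaining phenol is held in a hydrogen bond to the acetyl carbonyl and is much less nucleophilic.

Step 3
Reactants: 2 4-(benzyloxy)-3-bromobenzaldehyde; 4 2'-(benzyloxy)-6'-hydroxy-4'-methoxyacetophenone
Product: 5 (E)-1-[2-(benzyloxy)-6-hydroxy-4-methoxyphenyl]-3-[4-(benzyloxy)-3-bromophenyl]prop-2-en-1-one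
Conditions: KOH (50% aq), EtOH, rt
Reagents that add atoms: none
Why: Claisen–Schmidt condensation of the acetophenone enolate with a non-enolisable aldehyde should give the E-chalcone and leaves the free ortho-hydroxyl needed for ring closure.

Step 4
Reactants: 5 (E)-1-[2-(benzyloxy)-6-hydroxy-4-methoxyphenyl]-3-[4-(benzyloxy)-3-bromophenyl]prop-2-en-1-one
Product: 6 5-(benzyloxy)-2-[4-(benzyloxy)-3-bromophenyl]-7-methoxy-4H-chromen-4-one
Conditions: I2 (10 mol%), DMSO, 120 °C
Reagents that add atoms: none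
Why: Iodine-catalysed oxidative cyclisation of a 2'-hydroxychalcone (oxa-Michael closure, α-iodination, loss of HI, reoxidation of HI by DMSO) is the standard flavone synthesis and tolerates aryl bromides and benzyl ethers.

Step 5
Reactants: 6 5-(benzyloxy)-2-[4-(benzyloxy)-3-bromophenyl]-7-methoxy-4H-chromen-4-one
Product: 7 tert-butyl ArF-acetate
Conditions: BrZnCH2CO2tBu (1.5 equiv), Pd2(dba)3 (2.5 mol%), XPhos (10 mol%), THF, 60 °C
Reagents that add atoms: (2-tert-butoxy-2-oxoethyl)zinc bromide, CC(C)(C)OC(=O)C[Zn]Br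
Why: Negishi-type coupling of a Reformatsky reagent with an aryl bromide on a zerovalent palladium/biarylphosphine catalyst is a known route to arylacetic esters, and the mild zinc enolate should not touch the pyranone carbonyl.

Step 6
Reactants: 7 tert-butyl ArF-acetate
Product: 8 ArF-acetic acid
Conditions: TFA/CH2Cl2 (1:4), 0 °C to rt
Reagents that add atoms: none
Why: Acidolysis of the tert-butyl ester (E1 loss of isobutene) should free the acid, the aryl benzyl ethers being stable to dilute TFA over a short time.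

Step 7
Reactants: 9 phloroglucinol
Product: 10 5-hydroxycyclohexane-1,3-dione
Conditions: NaBH4, H2O, 0 °C to rt; then acidic ion-exchange resin
Reagents that add atoms: none
Why: Borohydride reduction of one carbonyl of the triketo tautomer of the phloroglucinolate is a known preparation of dihydrophloroglucinol, and the β-diketonate formed resists further hydride addition.

Step 8
Reactants: 10 5-hydroxycyclohexane-1,3-dione
Product: 12 5-[(tert-butyldimethylsilyl)oxy]cyclohexane-1,3-dione, via bis-silyl enone 11 (not isolated)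
Conditions: TBSCl (2.3 equiv), imidazole, DMF, rt; then 5% aq citric acid, THF, 0 °C
Reagents that add atoms: tert-butyldimethylsilyl chloride, CC(C)(C)[Si](C)(C)Cl
Why: Silylation covers both the carbinol and the enol oxygen, and the vinylogous silyl ester is hydrolysed selectively by cold dilute acid while the secondary silyl ether stays.

Step 9
Reactants: 8 ArF-acetic acid; 12 5-[(tert-butyldimethylsilyl)oxy]cyclohexane-1,3-dione
Product: 14 2-(ArF-acetyl)-5-[(tert-butyldimethylsilyl)oxy]-3-hydroxycyclohex-2-en-1-one (enol form of the triketone), via enol ester 13 (not isolated)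
Conditions: DCC, DMAP (1.2 equiv), CH2Cl2, 0 °C to rt
Reagents that add atoms: none
Why: Steglich O-acylation of the dione followed by DMAP-mediated O-to-C acyl migration through the acylpyridinium dionate pair is the established one-flask route to 2-acylcyclohexane-1,3-diones.

Step 10
Reactants: 14 2-(ArF-acetyl)-5-[(tert-butyldimethylsilyl)oxy]-3-hydroxycyclohex-2-en-1-one
Product: 15 2-(ArF-acetyl)-5-[(tert-butyldimethylsilyl)oxy]-3-methoxycyclohex-2-en-1-one
Conditions: TMSCHN2, toluene/MeOH (4:1), 0 °C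
Reagents that add atoms: trimethylsilyldiazomethane, C[Si](C)(C)C=[N+]=[N-]
Why: Diazoalkane O-methylation of the acidic ring enol needs no base, so E1cB loss of the silyloxy group cannot start, and 2-acyl-1,3-diones are expected to react at the ring oxygen to give the vinylogous methyl ester.

Step 11
Reactants: 15 2-(ArF-acetyl)-5-[(tert-butyldimethylsilyl)oxy]-3-methoxycyclohex-2-en-1-one
Product: 16 5-[(tert-butyldimethylsilyl)oxy]-3-methoxy-2-[(Z)-2-ArF-1-(trimethylsilyloxy)ethenyl]cyclohex-2-en-1-one
Conditions: TMSOTf (1.5 equiv), Et3N (3 equiv), CH2Cl2, −78 to 0 °C; non-aqueous work-up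
Reagents that add atoms: trimethylsilyl triflate, C[Si](C)(C)OS(=O)(=O)C(F)(F)F
Why: Soft enolisation should silylate the most acidic position, the benzylic methylene between the aryl ring and the exocyclic ketone, giving the Z enol silane under conditions too weakly basic to enolise the ring ketone and eliminate the silyloxy group.

Step 12
Reactants: 16 5-[(tert-butyldimethylsilyl)oxy]-3-methoxy-2-[(Z)-2-ArF-1-(trimethylsilyloxy)ethenyl]cyclohex-2-en-1-one; 17 4-(benzyloxy)benzaldehyde
Product: 19 (2S,3R)-3-ArF-2-[4-(benzyloxy)phenyl]-7-[(tert-butyldimethylsilyl)oxy]-2,3,7,8-tetrahydro-4H-chromene-4,5(6H)-dione, via aldol silyl ether 18 (not isolated)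
Conditions: (S)-BINOL (40 mol%), Ti(OiPr)4 (20 mol%), 4 Å MS, Et2O/CH2Cl2, −20 °C; then TFA (0.5 equiv), CH2Cl2, 0 °C
Reagents that add atoms: none
Why: Proposed new method: the titanium-bound aldehyde should be attacked at its Si face by the enol silane carbon C3 of 16 (Mukaiyama aldol mode with silyl transfer, giving 18), and on acidification the freed C2 oxygen adds to the vinylogous ester carbon C8a and expels methanol, so that C2–C3 and O1–C8a are made in one operation. The closest known reaction type is the BINOL–titanium catalysed formal hetero-Diels–Alder reaction of 1-methoxy-3-silyloxy dienes with aromatic aldehydes, which follows the same aldol-then-acid-closure course to 2-aryl-2,3-dihydropyran-4-ones; new here is that the diene terminus C8a is a fully substituted ring carbon and that C3 carries an aryl group. Ring C closes by a 6-endo-trig addition–elimination at C8a. C2 (S) is set by ligand-controlled Si-face approach, a sense inferred from allylations and aldol additions of aryl aldehydes with the same (S)-BINOL complex, and C3 (R) is set thermodynamically, any cis isomer equilibrating through the C3 enol under the acidic closure to the trans-2,3-diaryl arrangement. The step needs site selectivity for C3 over the ring methylenes (secured by the preformed enol silane), closure at C8a (secured by the methoxy leaving group on the carbon β to both the C4 and C5 carbonyls) and survival of the C7 silyloxy group (secured by the absence of base, so no E1cB elimination toward C6 or C8 can begin).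

Step 13
Reactants: 19 (2S,3R)-3-ArF-2-[4-(benzyloxy)phenyl]-7-[(tert-butyldimethylsilyl)oxy]-2,3,7,8-tetrahydro-4H-chromene-4,5(6H)-dione
Product: 20 (2S,3R)-3-ArF-2-[4-(benzyloxy)phenyl]-7-hydroxy-2,3,7,8-tetrahydro-4H-chromene-4,5(6H)-dione
Conditions: HF·pyridine, pyridine, THF, 0 °C
Reagents that add atoms: none
Why: Fluoride-driven cleavage of the secondary silyl ether in a weakly acidic buffered medium should free the C7 carbinol without base-induced β-elimination or opening of ring C.

Step 14
Reactants: 20 (2S,3R)-3-ArF-2-[4-(benzyloxy)phenyl]-7-hydroxy-2,3,7,8-tetrahydro-4H-chromene-4,5(6H)-dione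
Product: 22 (2S,3R)-3-ArF-2-[4-(benzyloxy)phenyl]-5,7-dihydroxy-2,3-dihydro-4H-chromen-4-one, via trione 21 (not isolated)
Conditions: Dess–Martin periodinane (1.2 equiv), CH2Cl2, 0 °C to rt
Reagents that add atoms: none
Why: Dess–Martin oxidation of the β-hydroxy ketone under near-neutral conditions should give the 5,7-dioxo ring, which enolises toward C6 and C8 to the aromatic 5,7-dihydroxy ring A without touching C2 or C3.

Step 15
Reactants: 22 (2S,3R)-3-ArF-2-[4-(benzyloxy)phenyl]-5,7-dihydroxy-2,3-dihydro-4H-chromen-4-one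
Product: 23 (2S,3R)-5,7-dihydroxy-3-[2-hydroxy-5-(5-hydroxy-7-methoxy-4-oxo-4H-chromen-2-yl)phenyl]-2-(4-hydroxyphenyl)-2,3-dihydro-4H-chromen-4-one
Conditions: H2 (1 atm), Pd/C (10%), EtOAc/MeOH, rt
Reagents that add atoms: none
Why: Catalytic hydrogenolysis removes the three aryl benzyl ethers under neutral conditions, the flavone double bond and the chromanone C2–O bond being slower to reduce at atmospheric pressure if the reaction is stopped at complete debenzylation.

**Compound list**

1 | 3-bromo-4-hydroxybenzaldehyde | O=Cc1ccc(O)c(Br)c1 | starting material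
2 | 4-(benzyloxy)-3-bromobenzaldehyde | O=Cc1ccc(OCc2ccccc2)c(Br)c1 | intermediate
3 | 2',6'-dihydroxy-4'-methoxyacetophenone | CC(=O)c1c(O)cc(OC)cc1O | starting material
4 | 2'-(benzyloxy)-6'-hydroxy-4'-methoxyacetophenone | CC(=O)c1c(O)cc(OC)cc1OCc1ccccc1 | intermediate
5 | (E)-1-[2-(benzyloxy)-6-hydroxy-4-methoxyphenyl]-3-[4-(benzyloxy)-3-bromophenyl]prop-2-en-1-one | COc1cc(O)c(C(=O)/C=C/c2ccc(OCc3ccccc3)c(Br)c2)c(OCc2ccccc2)c1 | intermediate
6 | 5-(benzyloxy)-2-[4-(benzyloxy)-3-bromophenyl]-7-methoxy-4H-chromen-4-one | COc1cc(OCc2ccccc2)c2c(=O)cc(-c3ccc(OCc4ccccc4)c(Br)c3)oc2c1 | intermediate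
7 | tert-butyl {2-(benzyloxy)-5-[5-(benzyloxy)-7-methoxy-4-oxo-4H-chromen-2-yl]phenyl}acetate | COc1cc(OCc2ccccc2)c2c(=O)cc(-c3ccc(OCc4ccccc4)c(CC(=O)OC(C)(C)C)c3)oc2c1 | intermediate
8 | {2-(benzyloxy)-5-[5-(benzyloxy)-7-methoxy-4-oxo-4H-chromen-2-yl]phenyl}acetic acid | COc1cc(OCc2ccccc2)c2c(=O)cc(-c3ccc(OCc4ccccc4)c(CC(=O)O)c3)oc2c1 | intermediate
9 | phloroglucinol (benzene-1,3,5-triol) | Oc1cc(O)cc(O)c1 | starting material
10 | 5-hydroxycyclohexane-1,3-dione (dihydrophloroglucinol) | O=C1CC(=O)CC(O)C1 | intermediate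
11 | 3,5-bis[(tert-butyldimethylsilyl)oxy]cyclohex-2-en-1-one (racemic) | CC(C)(C)[Si](C)(C)OC1CC(=O)C=C(O[Si](C)(C)C(C)(C)C)C1 | intermediate
12 | 5-[(tert-butyldimethylsilyl)oxy]cyclohexane-1,3-dione | CC(C)(C)[Si](C)(C)OC1CC(=O)CC(=O)C1 | intermediate
13 | 5-[(tert-butyldimethylsilyl)oxy]-3-oxocyclohex-1-en-1-yl ArF-acetate (racemic enol ester) | COc1cc(OCc2ccccc2)c2c(=O)cc(-c3ccc(OCc4ccccc4)c(CC(=O)OC4=CC(=O)CC(O[Si](C)(C)C(C)(C)C)C4)c3)oc2c1 | intermediate
14 | 2-(ArF-acetyl)-5-[(tert-butyldimethylsilyl)oxy]-3-hydroxycyclohex-2-en-1-one (enol form of the triketone; tautomers interconvert the ring carbonyls) | COc1cc(OCc2ccccc2)c2c(=O)cc(-c3ccc(OCc4ccccc4)c(CC(=O)C4=C(O)CC(O[Si](C)(C)C(C)(C)C)CC4=O)c3)oc2c1 | intermediate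
15 | 2-(ArF-acetyl)-5-[(tert-butyldimethylsilyl)oxy]-3-methoxycyclohex-2-en-1-one (racemic; 5R drawn) | COc1cc(OCc2ccccc2)c2c(=O)cc(-c3ccc(OCc4ccccc4)c(CC(=O)C4=C(OC)C[C@@H](O[Si](C)(C)C(C)(C)C)CC4=O)c3)oc2c1 | intermediate
16 | 5-[(tert-butyldimethylsilyl)oxy]-3-methoxy-2-[(Z)-2-ArF-1-(trimethylsilyloxy)ethenyl]cyclohex-2-en-1-one (racemic; 5R drawn) | COc1cc(OCc2ccccc2)c2c(=O)cc(-c3ccc(OCc4ccccc4)c(/C=C(\O[Si](C)(C)C)C4=C(OC)C[C@@H](O[Si](C)(C)C(C)(C)C)CC4=O)c3)oc2c1 | intermediate
17 | 4-(benzyloxy)benzaldehyde | O=Cc1ccc(OCc2ccccc2)cc1 | starting material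
18 | 2-{(2R,3S)-2-ArF-3-[4-(benzyloxy)phenyl]-3-(trimethylsilyloxy)propanoyl}-5-[(tert-butyldimethylsilyl)oxy]-3-methoxycyclohex-2-en-1-one (anti aldol silyl ether; ring carbinol R drawn; the C2 epimer of the propanoyl chain converges after closure) | COc1cc(OCc2ccccc2)c2c(=O)cc(-c3ccc(OCc4ccccc4)c([C@@H](C(=O)C4=C(OC)C[C@@H](O[Si](C)(C)C(C)(C)C)CC4=O)[C@H](O[Si](C)(C)C)c4ccc(OCc5ccccc5)cc4)c3)oc2c1 | intermediate
19 | (2S,3R)-3-ArF-2-[4-(benzyloxy)phenyl]-7-[(tert-butyldimethylsilyl)oxy]-2,3,7,8-tetrahydro-4H-chromene-4,5(6H)-dione (7R drawn; 7S epimer also present) | COc1cc(OCc2ccccc2)c2c(=O)cc(-c3ccc(OCc4ccccc4)c([C@H]4C(=O)C5=C(C[C@@H](O[Si](C)(C)C(C)(C)C)CC5=O)O[C@@H]4c4ccc(OCc5ccccc5)cc4)c3)oc2c1 | intermediate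
20 | (2S,3R)-3-ArF-2-[4-(benzyloxy)phenyl]-7-hydroxy-2,3,7,8-tetrahydro-4H-chromene-4,5(6H)-dione (7R drawn; 7S epimer also present) | COc1cc(OCc2ccccc2)c2c(=O)cc(-c3ccc(OCc4ccccc4)c([C@H]4C(=O)C5=C(C[C@@H](O)CC5=O)O[C@@H]4c4ccc(OCc5ccccc5)cc4)c3)oc2c1 | intermediate
21 | (2S,3R)-3-ArF-2-[4-(benzyloxy)phenyl]-2,3-dihydro-4H-chromene-4,5,7(6H,8H)-trione | COc1cc(OCc2ccccc2)c2c(=O)cc(-c3ccc(OCc4ccccc4)c([C@H]4C(=O)C5=C(CC(=O)CC5=O)O[C@@H]4c4ccc(OCc5ccccc5)cc4)c3)oc2c1 | intermediate
22 | (2S,3R)-3-ArF-2-[4-(benzyloxy)phenyl]-5,7-dihydroxy-2,3-dihydro-4H-chromen-4-one | COc1cc(OCc2ccccc2)c2c(=O)cc(-c3ccc(OCc4ccccc4)c([C@H]4C(=O)c5c(O)cc(O)cc5O[C@@H]4c4ccc(OCc5ccccc5)cc4)c3)oc2c1 | intermediate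
23 | (2S,3R)-5,7-dihydroxy-3-[2-hydroxy-5-(5-hydroxy-7-methoxy-4-oxo-4H-chromen-2-yl)phenyl]-2-(4-hydroxyphenyl)-2,3-dihydro-4H-chromen-4-one | COc1cc(O)c2c(=O)cc(-c3ccc(O)c([C@H]4C(=O)c5c(O)cc(O)cc5O[C@@H]4c4ccc(O)cc4)c3)oc2c1 | target

**Step count and risks**

Total step count: 15. Longest linear sequence: 12 steps (steps 1, 3, 4, 5, 6, 9, 10, 11, 12, 13, 14, 15).

Steps most likely to fail:

Step 12. The enol silane of 16 is cross-conjugated with the C5 carbonyl and may be too weak a nucleophile for the titanium-bound aldehyde. The pyranone carbonyl of the flavone half may sequester the Lewis acid, facial selectivity may be poor, and acid may ionise the 4-alkoxybenzylic C2–O bond and erode the configuration at C2. The fallback uses known chemistry, gives up asymmetric induction and resolves late. It sets out from triketone 14 and aldehyde 17. Amine-catalysed Knoevenagel condensation at the arylacetyl methylene (pyrrolidine, AcOH, toluene, reflux with removal of water) should give the 2,3-diarylacryloyl dione F1. Its ring enol oxygen then adds to the enone β-carbon in a 6-endo oxa-Michael closure (p-TsOH cat., toluene, 60 °C) to give the racemic trans silyl ether F2. The conditions of steps 13 and 14 would take F2 to the racemic alcohol F3 and on to the racemic 5,7-dihydroxy chromanone F4. Preparative HPLC of F4 on a chiral stationary phase (amylose tris(3,5-dimethylphenylcarbamate)) would deliver 22, where the route is rejoined for step 15.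

Step 14. Dehydration of the β-hydroxy ketone, before or during oxidation, would aromatise ring A with loss of the 7-oxygen, and the electron-rich phenolic product may be over-oxidised by the hypervalent iodine reagent. The fallback sets out from silyl ether 19 and replaces steps 13 and 14. Aerobic α,β-dehydrogenation of the ring-A ketone across C6–C7 with Pd(OCOCF3)2 (cat.), DMSO, O2 (1 atm), 60 °C is a known conversion of cyclohexenones into phenols, running through an enolate of divalent palladium and β-hydride elimination. It keeps the C7 oxygen silylated throughout and should give the aromatic 7-silyloxy-5-hydroxy chromanone F5; the secondary C6 position is expected to react ahead of the tertiary C3. HF·pyridine in THF then cleaves the aryl silyl ether and the route is rejoined at 22.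

Step 10. Alkylation may occur at the exocyclic enol oxygen or at carbon, giving a constitutional isomer that cannot serve as the diene. The fallback sets out from triketone 14. Oxalyl chloride with catalytic DMF in CH2Cl2 at 0 °C converts 2-acylcyclohexane-1,3-diones at the ring oxygen into the vinylogous acid chloride F6. Methanol and Et3N in CH2Cl2 at 0 °C then replace chloride by addition–elimination, and the route is rejoined at 15.

**Further compounds**

F1 | step 12 | 2-[(E)-2-ArF-3-(4-benzyloxyphenyl)prop-2-enoyl]-5-[(tert-butyldimethylsilyl)oxy]-3-hydroxycyclohex-2-en-1-one | COc1cc(OCc2ccccc2)c2c(=O)cc(-c3ccc(OCc4ccccc4)c(/C(=C\c4ccc(OCc5ccccc5)cc4)C(=O)C4=C(O)CC(O[Si](C)(C)C(C)(C)C)CC4=O)c3)oc2c1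
F2 | step 12 | racemic trans silyl ether (racemate of 19, both C7 configurations; the 2R,3S antipode is drawn) | COc1cc(OCc2ccccc2)c2c(=O)cc(-c3ccc(OCc4ccccc4)c([C@@H]4C(=O)C5=C(CC(O[Si](C)(C)C(C)(C)C)CC5=O)O[C@H]4c4ccc(OCc5ccccc5)cc4)c3)oc2c1
F3 | step 12 | racemic alcohol (racemate of 20, both C7 configurations; the 2R,3S antipode is drawn) | COc1cc(OCc2ccccc2)c2c(=O)cc(-c3ccc(OCc4ccccc4)c([C@@H]4C(=O)C5=C(CC(O)CC5=O)O[C@H]4c4ccc(OCc5ccccc5)cc4)c3)oc2c1
F4 | step 12 | racemic 5,7-dihydroxy chromanone (racemate of 22; the 2R,3S antipode is drawn) | COc1cc(OCc2ccccc2)c2c(=O)cc(-c3ccc(OCc4ccccc4)c([C@@H]4C(=O)c5c(O)cc(O)cc5O[C@H]4c4ccc(OCc5ccccc5)cc4)c3)oc2c1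
F5 | step 14 | (2S,3R)-3-ArF-2-[4-(benzyloxy)phenyl]-7-[(tert-butyldimethylsilyl)oxy]-5-hydroxy-2,3-dihydro-4H-chromen-4-one | COc1cc(OCc2ccccc2)c2c(=O)cc(-c3ccc(OCc4ccccc4)c([C@H]4C(=O)c5c(O)cc(O[Si](C)(C)C(C)(C)C)cc5O[C@@H]4c4ccc(OCc5ccccc5)cc4)c3)oc2c1
F6 | step 10 | 2-(ArF-acetyl)-3-chloro-5-[(tert-butyldimethylsilyl)oxy]cyclohex-2-en-1-one (racemic) | COc1cc(OCc2ccccc2)c2c(=O)cc(-c3ccc(OCc4ccccc4)c(CC(=O)C4=C(Cl)CC(O[Si](C)(C)C(C)(C)C)CC4=O)c3)oc2c1
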